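The ratio of left-handed substrate left to left-handed substrate charged is the number we follow. In the alder run at 10.0 s it gives 290 /M/s: this is the specific loss constant, the natural logarithm of charged over left, divided by time and by the catalyst charged, a pseudo-first-order constant per catalyst. The cedar run at 10.0 s gives 308 /M/s, so at equal [partner] we expect an order in free catalyst of about one.

the same everywhere: left-handed substrate 34 mM; right-handed substrate 34 mM
- cedar: partner 51 mM; free catalyst 0.17 mM; run made earlier
- alder: partner 51 mM; free catalyst 0.26 mM; run made earlier
- larch: partner 100 mM; free catalyst 0.34 mM; run made earlier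
- flask: partner 51.0 mM; free catalyst 0.34 mM

| run | time / s | left-handed product / % | left-handed substrate / % |
|---|---|---|---|
| cedar | 10.0 | 21.0 | 29.6 |
| cedar | 12.0 | 23.6 | 26.6 |
| cedar | 20.0 | 29.9 | 19.4 |
| cedar | 25.0 | 32.8 | 16.1 |
| cedar | 40.0 | 37.6 | 11.9 |
| cedar | 60.0 | 41.3 | 9.4 |
| cedar | 90.0 | 41.9 | 8.1 |
| alder | 10.0 | 27.5 | 23.5 |
| alder | 15.0 | 33.2 | 16.5 |
| alder | 25.0 | 39.1 | 9.9 |
| alder | 40.0 | 42.8 | 5.4 |
| alder | 60.0 | 45.0 | 4.0 |
| alder | 80.0 | 45.3 | 4.0 |
| alder | 90.0 | 45.7 | 4.7 |
| larch | 20.0 | 50.0 | 0 |
| larch | 40.0 | 49.9 | 0.2 |
| larch | 60.0 | 49.3 | 0.9 |
| larch | 80.0 | 49.9 | 0 |
| larch | 90.0 | 49.7 | 0.2 |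

(standard deviation of a reading: 0.5 percentage points)

- free catalyst is single-handed; left-handed substrate and right-handed substrate are mirror images of each other, charged as a racemate, each of them at the stated concentration
- reactions considered so far: free catalyst + left-handed substrate <-> catalyst intermediate A; free catalyst + right-handed substrate <-> catalyst intermediate B; partner -> decomposed reagent; partner + catalyst intermediate B -> free catalyst + right-handed product; partner + catalyst intermediate A -> free catalyst + left-handed product
- what is bound to the catalyst counts as converted

* apparent order in partner when 5.0 % of the left-handed substrate and right-handed substrate together are converted (percent change of the rate of making left-handed product for one percent more partner charged)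
* apparent order in free catalyst when 5.0 % of the left-handed substrate and right-handed substrate together are converted (percent change of the rate of making left-handed product for one percent more free catalyst charged)

For [partner] we bracket. From above: partner enters the rate once, and at the conversion asked about 3.40 mM of it is used, so we put the order at most near 1.07. From below: the highest larch reading of left-handed substrate is 0.9 %, and taken as a ceiling at 20.0 s it gives a constant of at least 591 /M/s. Larch mean [partner] is at most 100 mM. For alder we allow as much again for right-handed product and decay as for left-handed product, which leaves a mean of 32.3 mM. Our floor is therefore 0.628.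

The forecast says “Doubling partner therefore at least doubles the rate” and gives 1 for partner, within our bracket, and 1 for free catalyst.

The flask gives 0.86, inside the bracket, and 1.0.

    free catalyst + left-handed substrate ⇌ catalyst intermediate A (K = 230 /M, k = 2000 /M/s)
    free catalyst + right-handed substrate ⇌ catalyst intermediate B (K = 51.0 /M, k = 360 /M/s)
    partner → decomposed reagent (k = 0.0180 /s)
    partner + catalyst intermediate B → free catalyst + right-handed product (k = 150 /M/s)
    partner + catalyst intermediate A → free catalyst + left-handed product (k = 400 /M/s)

In the flask, by 0.200 min, with partner still there, left-handed substrate had fallen to 14.8 % of the two substrates charged together, a specific loss constant of 298 /M/s, and partner stood at 31.8 % of its charge. Partner, the limiting reagent, was down to 1.02 % of its charge at 1.00 min, and at 2.00 min the flask held, unbound, 5.8 % of its charged left-handed substrate and 74 % of its charged right-handed substrate.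

The earlier runs and the new flask were computed with constants of no real substance; scatter was added.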